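The route rests on cutting the O1–C7a aryl ether bond of the dihydrofuran (ring D). This bond joins ring C to the carbinol oxygen and lies outside both stereocentres, C2 and C3, so it can be made last without touching them. One copper-catalysed intramolecular O-arylation turns an open-chain anti aldol product into the cis-2,3-disubstituted dihydrobenzofuran with retention, closing ring D and leaving C5 free for attachment of ring B. The precursor is the (1R,2R)-2-(2-bromo-3-methoxyphenyl)-1-arylpropane-1,3-diol whose primary hydroxyl is a triisopropylsilyl ether (too bulky to migrate to the reacting alkoxide) and whose ring E phenol is a tosylate.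

Key step: step 6

Remark: the target is taken exactly as drawn, i.e. a cis (2R,3R) dihydrobenzofuran and a tetrahydrofuran in which aryl, hydroxymethyl and benzyl are all cis and the tertiary hydroxyl is trans to them; compounds 1, 3, 4, 14, 18, 25 and (R)-TRIP are assumed purchasable.
Remark: ring A = benzyl guaiacyl ring, B = tetrahydrofuran, C and D = benzo and dihydrofuran rings, E = aryl on C2; TIPS = triisopropylsilyl, Ts = 4-methylphenylsulfonyl, Bpin = 4,4,5,5-tetramethyl-1,3,2-dioxaborolan-2-yl, Bf = the 5-yl group of compound 11.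

Step 1
Reactants: 1 vanillin
Product: 2 4-formyl-2-methoxyphenyl 4-methylbenzenesulfonate
Conditions: TsCl, Et3N, DMAP (cat.), CH2Cl2, 0 °C to rt
Reagents that add atoms: 4-methylbenzenesulfonyl chloride, Cc1ccc(cc1)S(Cl)(=O)=O
Why: O-sulfonylation of a phenol with a sulfonyl chloride and amine base is reliable, and the tosylate later deactivates ring E and withstands hydride, carbonate and organomagnesium reagents.

Step 2
Reactants: 3 (2-bromo-3-methoxyphenyl)acetic acid; 4 (R)-4-benzyl-1,3-oxazolidin-2-one
Product: 6 (4R)-4-benzyl-3-[(2-bromo-3-methoxyphenyl)acetyl]-1,3-oxazolidin-2-one, via mixed pivalic anhydride 5 (not isolated)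
Conditions: PivCl, Et3N, THF, −20 °C; then 4, LiCl, −20 °C to rt
Reagents that add atoms: none
Why: N-acylation of the oxazolidinone through the mixed anhydride with LiCl activation avoids an acid chloride, and thus ketene formation, from the enolisable arylacetic acid.

Step 3
Reactants: 6 N-arylacetyl oxazolidinone; 2 O-tosylvanillin
Product: 8 (4R)-4-benzyl-3-[(2S,3R)-2-(2-bromo-3-methoxyphenyl)-3-hydroxy-3-(3-methoxy-4-tosyloxyphenyl)propanoyl]-1,3-oxazolidin-2-one, via trimethylsilyl ether 7 (not isolated)
Conditions: MgCl2 (20 mol%), Et3N, TMSCl, EtOAc, rt; then MeOH, TFA (cat.)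
Reagents that add atoms: none
Why: Evans MgCl2-catalysed direct anti aldol: soft enolisation gives the chelated Z magnesium enolate, which should add through a boat transition state on the face away from the auxiliary benzyl group, setting C2 (S) and C3 (R) together, while TMSCl traps the aldolate so that the adduct cannot revert.

Step 4
Reactants: 8 anti aldol adduct
Product: 9 (1R,2R)-2-(2-bromo-3-methoxyphenyl)-1-(3-methoxy-4-tosyloxyphenyl)propane-1,3-diol
Conditions: LiBH4, MeOH (2 equiv), THF, 0 °C
Reagents that add atoms: none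
Why: Reductive cleavage of the N-acyl oxazolidinone with LiBH4 is selective for the exocyclic carbonyl and fast at 0 °C, so neither stereocentre nor the aryl bromide and tosylate should be affected.

Step 5
Reactants: 9 anti diol
Product: 10 (1R,2R)-2-(2-bromo-3-methoxyphenyl)-1-(3-methoxy-4-tosyloxyphenyl)-3-(triisopropylsilyloxy)propan-1-ol
Conditions: TIPSCl, imidazole, DMF, 0 °C to rt
Reagents that add atoms: chlorotriisopropylsilane, CC(C)[Si](Cl)(C(C)C)C(C)C
Why: Silylation with the bulky chlorosilane is selective for the primary over the secondary benzylic hydroxyl.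

Step 6
Reactants: 10 anti bromo alcohol
Product: 11 (2R,3R)-7-methoxy-2-(3-methoxy-4-tosyloxyphenyl)-3-[(triisopropylsilyloxy)methyl]-2,3-dihydro-1-benzofuran
Conditions: CuI (10 mol%), 3,4,7,8-tetramethyl-1,10-phenanthroline (20 mol%), Cs2CO3, toluene, 110 °C
Reagents that add atoms: none
Why: The caesium alkoxide of the secondary alcohol passes to the phenanthroline-bound monovalent copper centre, the copper alkoxide inserts into the neighbouring C–Br bond, and the trivalent copper aryl alkoxide collapses by C–O reductive elimination to form O1–C7a. The closest known reaction type is the Ullmann-type copper-catalysed intramolecular etherification of aryl bromides with aliphatic alcohols that gives 2,3-dihydrobenzofurans. Ring D closes in a 5-exo-trig mode at the aryl carbon. No stereocentre is created: the C2–O and C3–C3a bonds are never broken, so the (1R,2R) anti arrangement passes with retention into the cis ring, and the electron-poor tosyloxy group keeps the benzylic carbinol from ionising. The step needs selectivity for the secondary alkoxide and for C–Br over the aryl sulfonate. The first is secured by the non-migrating TIPS ether, which masks the primary oxygen that could otherwise close an isomeric five-membered ring on the same carbon, and the second by copper, which does not insert into aryl tosylates and, unlike palladium, does not oxidise the alkoxide by β-hydride elimination.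

Step 7
Reactants: 11 cis-dihydrobenzofuran
Product: 12 (2R,3R)-5-bromo-7-methoxy-2-(3-methoxy-4-tosyloxyphenyl)-3-[(triisopropylsilyloxy)methyl]-2,3-dihydro-1-benzofuran
Conditions: NBS, MeCN, 0 °C, dark
Reagents that add atoms: N-bromosuccinimide, O=C1CCC(=O)N1Br
Why: Electrophilic aromatic bromination should go to C5, para to the ring oxygen O1 of the dialkoxy-substituted ring C, because ring E is deactivated by its sulfonate.

Step 8
Reactants: 12 aryl bromide
Product: 13 (2R,3R)-7-methoxy-2-(3-methoxy-4-tosyloxyphenyl)-3-[(triisopropylsilyloxy)methyl]-2,3-dihydro-1-benzofuran-5-carbaldehyde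
Conditions: Pd(OAc)2 (1 mol%), di(1-adamantyl)-n-butylphosphine (3 mol%), TMEDA, CO/H2 (1:1, 5 bar), toluene, 100 °C
Reagents that add atoms: carbon monoxide, [C-]#[O+]
Why: Palladium-catalysed reductive carbonylation of the aryl bromide should give the aldehyde without an aryllithium or aryl Grignard intermediate that could attack the sulfonate, and the aryl tosylate is inert to this catalyst.

Step 9
Reactants: 14 but-2-yne-1,4-diol
Product: 16 (Z)-2-iodobut-2-ene-1,4-diol, via cyclic alkenylalanate 15 (not isolated)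
Conditions: NaAlH2(OCH2CH2OMe)2 (2.5 equiv), THF, 0 °C to rt; then I2, −78 to 0 °C
Reagents that add atoms: iodine, II
Why: Hydroxyl-directed trans-hydroalumination of the propargylic alcohol followed by iodinolysis of the C–Al bond with retention places iodine cis to the CH2OH group on the neighbouring alkene carbon.

Step 10
Reactants: 16 iodo diol
Product: 17 (Z)-2-iodobut-2-ene-1,4-diyl diacetate
Conditions: Ac2O, pyridine, DMAP (cat.), CH2Cl2, 0 °C to rt
Reagents that add atoms: acetic anhydride, CC(=O)OC(C)=O
Why: Standard DMAP-catalysed O-acetylation of two primary allylic hydroxyls installs the later leaving group and the protecting group of the ring B hydroxymethyl in one operation.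

Step 11
Reactants: 17 alkenyl iodide; 18 2-(iodomethyl)-4,4,5,5-tetramethyl-1,3,2-dioxaborolane
Product: 20 (E)-2-[(Bpin)methyl]but-2-ene-1,4-diyl diacetate (CH2Bpin cis to the C4 acetoxymethyl group), via borylmethylzinc iodide 19 (not isolated)
Conditions: Zn dust (activated), THF, rt; then 17, Pd(PPh3)4 (3 mol%), THF, 0 °C to rt
Reagents that add atoms: none
Why: Negishi coupling of the (pinacolboryl)methylzinc reagent with an alkenyl iodide goes with retention of alkene geometry, and oxidative addition of the C–I bond to zerovalent palladium at or below room temperature should outrun ionisation of the allylic acetates.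

Step 12
Reactants: 13 aldehyde; 20 allylboronate
Product: 22 (2R)-2-[(R)-Bf(hydroxy)methyl]-3-methylidenebutane-1,4-diyl diacetate, via O-boryl ether 21 (not isolated)
Conditions: (R)-TRIP (5 mol%), 4 Å MS, toluene, −30 to 0 °C; then NaHCO3 (aq)
Reagents that add atoms: none
Why: Chiral phosphoric acid-catalysed allylboration through a closed chair transition state: the acid should direct the allyl unit to the Re face of the aldehyde, setting the carbinol centre (R), and the acetoxymethyl group cis to the borylmethyl group sits axial, setting the adjacent centre (R) syn to the new hydroxyl.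

Step 13
Reactants: 22 homoallylic alcohol
Product: 23 [(2R,3R)-2-Bf-4-methylideneoxolan-3-yl]methyl acetate
Conditions: Pd(PPh3)4 (5 mol%), Et3N, THF, 60 °C
Reagents that add atoms: none
Why: Tsuji–Trost intramolecular allylic etherification: zerovalent palladium ionises only the allylic acetate, and the secondary hydroxyl closes ring B by 5-exo attack on either of the two equivalent CH2 termini of the π-allyl complex without touching the two stereocentres.

Step 14
Reactants: 23 methylidene oxolane
Product: 24 [(3R,6R,7R)-6-Bf-1,5-dioxaspiro[2.4]heptan-7-yl]methyl acetate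
Conditions: mCPBA, NaHCO3, CH2Cl2, 0 °C
Reagents that add atoms: 3-chloroperoxybenzoic acid, OOC(=O)c1cccc(Cl)c1
Why: Prilezhaev epoxidation of the exocyclic alkene should occur on the ring face opposite to the cis aryl and acetoxymethyl groups, so the spiro carbon (3R) receives its oxygen trans to both.

Step 15
Reactants: 25 4-bromo-2-methoxyphenol
Product: 26 (4-bromo-2-methoxyphenoxy)triisopropylsilane
Conditions: TIPSCl, imidazole, DMF, rt
Reagents that add atoms: chlorotriisopropylsilane, CC(C)[Si](Cl)(C(C)C)C(C)C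
Why: Standard silylation of a phenol; the aryl TIPS ether survives magnesium insertion and is removed later together with the alkyl TIPS ether.

Step 16
Reactants: 24 spiro-epoxide; 26 aryl bromide
Product: 29 (3S,4R,5R)-5-Bf-4-(hydroxymethyl)-3-{[3-methoxy-4-(triisopropylsilyloxy)phenyl]methyl}oxolan-3-ol, via aryl Grignard reagent 27 (not isolated), via ring-opened acetate 28 (not isolated)
Conditions: 26, Mg, THF, 45 °C; then 24, CuI (10 mol%), THF, −40 to 0 °C (5 equiv of 27); NH4Cl (aq)
Reagents that add atoms: none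
Why: Copper-catalysed SN2 opening of the 2,2-disubstituted epoxide by the aryl Grignard reagent at its CH2 carbon installs the benzyl group without breaking the tertiary C–O bond, so the configuration from step 14 is kept, and the excess reagent then removes the acetate by acyl addition.

Step 17
Reactants: 29 bis-silyl ether
Product: 30 (3S,4R,5R)-5-[(2R,3R)-3-(hydroxymethyl)-7-methoxy-2-(3-methoxy-4-tosyloxyphenyl)-2,3-dihydro-1-benzofuran-5-yl]-3-[(4-hydroxy-3-methoxyphenyl)methyl]-4-(hydroxymethyl)oxolan-3-ol
Conditions: TBAF, THF, 0 °C to rt; NH4Cl (aq)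
Reagents that add atoms: none
Why: Fluoride-induced desilylation cleaves the aryl and the primary alkyl TIPS ethers while the aryl tosylate stays, so no phenoxide is yet formed para to C2 of the dihydrobenzofuran.

Step 18
Reactants: 30 aryl tosylate
Product: 31 (3S,4R,5R)-3-[(4-hydroxy-3-methoxyphenyl)methyl]-5-[(2R,3R)-2-(4-hydroxy-3-methoxyphenyl)-3-(hydroxymethyl)-7-methoxy-2,3-dihydro-1-benzofuran-5-yl]-4-(hydroxymethyl)oxolan-3-ol (CNP0284796.1)
Conditions: Mg turnings, MeOH, rt, sonication
Reagents that add atoms: none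
Why: Reductive S–O cleavage of the aryl sulfonate by magnesium in methanol frees the last phenol at room temperature, under conditions that should be too mild to open the cis-dihydrofuran through a quinone methide.

Compound list
1 | vanillin | COc1cc(C=O)ccc1O | starting material
2 | 4-formyl-2-methoxyphenyl 4-methylbenzenesulfonate | COc1cc(C=O)ccc1OS(=O)(=O)c1ccc(C)cc1 | intermediate
3 | (2-bromo-3-methoxyphenyl)acetic acid | COc1cccc(CC(=O)O)c1Br | starting material
4 | (R)-4-benzyl-1,3-oxazolidin-2-one | O=C1N[C@H](Cc2ccccc2)CO1 | starting material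
5 | (2-bromo-3-methoxyphenyl)acetic pivalic anhydride | COc1cccc(CC(=O)OC(=O)C(C)(C)C)c1Br | intermediate
6 | (4R)-4-benzyl-3-[(2-bromo-3-methoxyphenyl)acetyl]-1,3-oxazolidin-2-one | COc1cccc(CC(=O)N2[C@H](Cc3ccccc3)COC2=O)c1Br | intermediate
7 | trimethylsilyl ether of 8 | COc1cccc(c1Br)[C@H](C(=O)N2[C@H](Cc3ccccc3)COC2=O)[C@H](c4ccc(OS(=O)(=O)c5ccc(C)cc5)c(OC)c4)O[Si](C)(C)C | intermediate
8 | (4R)-4-benzyl-3-[(2S,3R)-2-(2-bromo-3-methoxyphenyl)-3-hydroxy-3-(3-methoxy-4-tosyloxyphenyl)propanoyl]-1,3-oxazolidin-2-one | COc1cccc(c1Br)[C@H](C(=O)N2[C@H](Cc3ccccc3)COC2=O)[C@H](c4ccc(OS(=O)(=O)c5ccc(C)cc5)c(OC)c4)O | intermediate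
9 | (1R,2R)-2-(2-bromo-3-methoxyphenyl)-1-(3-methoxy-4-tosyloxyphenyl)propane-1,3-diol | COc1cccc(c1Br)[C@H](CO)[C@H](c2ccc(OS(=O)(=O)c3ccc(C)cc3)c(OC)c2)O | intermediate
10 | (1R,2R)-2-(2-bromo-3-methoxyphenyl)-1-(3-methoxy-4-tosyloxyphenyl)-3-(triisopropylsilyloxy)propan-1-ol | COc1cccc(c1Br)[C@H](CO[Si](C(C)C)(C(C)C)C(C)C)[C@H](c2ccc(OS(=O)(=O)c3ccc(C)cc3)c(OC)c2)O | intermediate
11 | (2R,3R)-7-methoxy-2-(3-methoxy-4-tosyloxyphenyl)-3-[(triisopropylsilyloxy)methyl]-2,3-dihydro-1-benzofuran | c1cc(OC)c2c(c1)[C@H](CO[Si](C(C)C)(C(C)C)C(C)C)[C@H](c3ccc(OS(=O)(=O)c4ccc(C)cc4)c(OC)c3)O2 | intermediate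
12 | 5-bromo derivative of 11 | Brc1cc(OC)c2c(c1)[C@H](CO[Si](C(C)C)(C(C)C)C(C)C)[C@H](c3ccc(OS(=O)(=O)c4ccc(C)cc4)c(OC)c3)O2 | intermediate
13 | 5-carbaldehyde derivative of 11 | O=Cc1cc(OC)c2c(c1)[C@H](CO[Si](C(C)C)(C(C)C)C(C)C)[C@H](c3ccc(OS(=O)(=O)c4ccc(C)cc4)c(OC)c3)O2 | intermediate
14 | but-2-yne-1,4-diol | OCC#CCO | starting material
15 | cyclic alkenylalanate (idealised; second hydroxyl drawn free) | [Na+].COCCO[Al-]1(OCCOC)OCC=C1CO | intermediate
16 | (Z)-2-iodobut-2-ene-1,4-diol | OC/C=C(\I)CO | intermediate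
17 | (Z)-2-iodobut-2-ene-1,4-diyl diacetate | CC(=O)OC/C=C(\I)COC(C)=O | intermediate
18 | 2-(iodomethyl)-4,4,5,5-tetramethyl-1,3,2-dioxaborolane | ICB1OC(C)(C)C(C)(C)O1 | starting material
19 | [(Bpin)methyl]zinc iodide | I[Zn]CB1OC(C)(C)C(C)(C)O1 | intermediate
20 | (E)-2-[(Bpin)methyl]but-2-ene-1,4-diyl diacetate | CC(=O)OC/C=C(\CB1OC(C)(C)C(C)(C)O1)COC(C)=O | intermediate
21 | O-Bpin ether of 22 | CC1(C)OB(O[C@@H](c2cc(OC)c3c(c2)[C@H](CO[Si](C(C)C)(C(C)C)C(C)C)[C@H](c4ccc(OS(=O)(=O)c5ccc(C)cc5)c(OC)c4)O3)[C@H](C(=C)COC(C)=O)COC(C)=O)OC1(C)C | intermediate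
22 | (2R)-2-[(R)-Bf(hydroxy)methyl]-3-methylidenebutane-1,4-diyl diacetate | O[C@@H](c1cc(OC)c2c(c1)[C@H](CO[Si](C(C)C)(C(C)C)C(C)C)[C@H](c3ccc(OS(=O)(=O)c4ccc(C)cc4)c(OC)c3)O2)[C@H](C(=C)COC(C)=O)COC(C)=O | intermediate
23 | [(2R,3R)-2-Bf-4-methylideneoxolan-3-yl]methyl acetate | C=C1CO[C@@H](c2cc(OC)c3c(c2)[C@H](CO[Si](C(C)C)(C(C)C)C(C)C)[C@H](c4ccc(OS(=O)(=O)c5ccc(C)cc5)c(OC)c4)O3)[C@H]1COC(C)=O | intermediate
24 | [(3R,6R,7R)-6-Bf-1,5-dioxaspiro[2.4]heptan-7-yl]methyl acetate | C1[C@@]2(O1)CO[C@@H](c3cc(OC)c4c(c3)[C@H](CO[Si](C(C)C)(C(C)C)C(C)C)[C@H](c5ccc(OS(=O)(=O)c6ccc(C)cc6)c(OC)c5)O4)[C@H]2COC(C)=O | intermediate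
25 | 4-bromo-2-methoxyphenol | COc1cc(Br)ccc1O | starting material
26 | (4-bromo-2-methoxyphenoxy)triisopropylsilane | COc1cc(Br)ccc1O[Si](C(C)C)(C(C)C)C(C)C | intermediate
27 | [3-methoxy-4-(triisopropylsilyloxy)phenyl]magnesium bromide | COc1cc([Mg]Br)ccc1O[Si](C(C)C)(C(C)C)C(C)C | intermediate
28 | acetate of 29 at the oxolane 4-hydroxymethyl group | COc1cc(C[C@@]2(O)CO[C@@H](c3cc(OC)c4c(c3)[C@H](CO[Si](C(C)C)(C(C)C)C(C)C)[C@H](c5ccc(OS(=O)(=O)c6ccc(C)cc6)c(OC)c5)O4)[C@H]2COC(C)=O)ccc1O[Si](C(C)C)(C(C)C)C(C)C | intermediate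
29 | (3S,4R,5R)-5-Bf-4-(hydroxymethyl)-3-{[3-methoxy-4-(triisopropylsilyloxy)phenyl]methyl}oxolan-3-ol | COc1cc(C[C@@]2(O)CO[C@@H](c3cc(OC)c4c(c3)[C@H](CO[Si](C(C)C)(C(C)C)C(C)C)[C@H](c5ccc(OS(=O)(=O)c6ccc(C)cc6)c(OC)c5)O4)[C@H]2CO)ccc1O[Si](C(C)C)(C(C)C)C(C)C | intermediate
30 | ring E tosylate of the target | COc1cc(C[C@@]2(O)CO[C@@H](c3cc(OC)c4c(c3)[C@H](CO)[C@H](c5ccc(OS(=O)(=O)c6ccc(C)cc6)c(OC)c5)O4)[C@H]2CO)ccc1O | intermediate
31 | CNP0284796.1 | COc1cc(C[C@@]2(O)CO[C@@H](c3cc(OC)c4c(c3)[C@H](CO)[C@H](c3ccc(O)c(OC)c3)O4)[C@H]2CO)ccc1O | target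

Total step count: 18. Longest linear sequence: 13 steps (3 → 6 → 8 → 9 → 10 → 11 → 12 → 13 → 22 → 23 → 24 → 29 → 30 → 31).

Steps most likely to fail

Step 6. Oxidative addition at the bromide, which is flanked on both sides, may be slow, so that sulfonyl transfer from the aryl tosylate to the alkoxide or hydrodebromination takes over. The fallback sets out from 10 and makes the same O1–C7a bond oxidatively, with the arene as the nucleophilic partner and no alkoxide. Miyaura borylation (B2pin2, KOAc, Pd(dppf)Cl2, dioxane, 90 °C) would give the aryl pinacol boronate F1. KHF2 in aqueous MeOH would convert it into the potassium aryltrifluoroborate F2. Chan–Lam-type etherification (Cu(OAc)2, DMAP, 4 Å MS, O2, CH2Cl2, rt) should then join the secondary hydroxyl to the borylated carbon with the carbinol untouched, coming back to the route at 11.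

Step 12. Enantiofacial discrimination may be incomplete, because the acetate carbonyls can compete for the hydrogen bond of the acid and the hindered reagent may need temperatures at which uncatalysed addition sets in. The resulting epimers would differ from the desired one only relative to remote stereocentres and would be hard to separate. The fallback sets out from 20 and moves the chiral controller from a catalyst onto boron. KHF2 would give the potassium allyltrifluoroborate F3. TMSCl with (R)-3,3'-bis(trifluoromethyl)-1,1'-bi-2-naphthol (or its antipode, whichever places the allyl group on the Re face) would give the binaphthol allylboronate F4. This stoichiometric chiral reagent would be added to 13 in toluene at −78 °C without any acid, and aqueous work-up comes back to the route at 22.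

Step 3. Anti selectivity may erode through reversible aldolisation and epimerisation of the acidic α-aryl centre before silyl trapping. The fallback sets out from 3 and 2 and builds both centres by a stereospecific addition to an alkene. Perkin condensation (Ac2O, Et3N, 110 °C) would give the (E)-2,3-diarylacrylic acid F5 with the two aryl groups cis. Reduction through the mixed carbonic anhydride (ClCO2Et, Et3N; then NaBH4, THF/H2O) would give the allylic alcohol F6, and TIPSCl with imidazole the silyl ether F7. Asymmetric hydroboration with monoisopinocampheylborane (IpcBH2 of the handedness that gives the 1R,2R product, THF, −25 °C; then NaBO3·4H2O) would add H and OH syn, with boron on the CH carbon. For this alkene geometry that is the anti arrangement, and the sequence comes back to the route at 10.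

Further compounds
F1 | step 6 | (1R,2R)-1-(3-methoxy-4-tosyloxyphenyl)-2-[3-methoxy-2-(Bpin)phenyl]-3-(triisopropylsilyloxy)propan-1-ol | COc1cccc(c1B2OC(C)(C)C(C)(C)O2)[C@H](CO[Si](C(C)C)(C(C)C)C(C)C)[C@H](c3ccc(OS(=O)(=O)c4ccc(C)cc4)c(OC)c3)O
F2 | step 6 | potassium trifluoroborate corresponding to F1 | [K+].COc1cccc(c1[B-](F)(F)F)[C@H](CO[Si](C(C)C)(C(C)C)C(C)C)[C@H](c2ccc(OS(=O)(=O)c3ccc(C)cc3)c(OC)c2)O
F3 | step 12 | potassium (E)-[4-acetoxy-2-(acetoxymethyl)but-2-en-1-yl]trifluoroborate | [K+].CC(=O)OC/C=C(\C[B-](F)(F)F)COC(C)=O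
F4 | step 12 | (R)-3,3'-bis(trifluoromethyl)-1,1'-bi-2-naphthol ester of the allylboronic acid of 20 | CC(=O)OC/C=C(\CB1Oc2c(C(F)(F)F)cc3ccccc3c2-c2c(O1)c(C(F)(F)F)cc3ccccc23)COC(C)=O
F5 | step 3 | (E)-2-(2-bromo-3-methoxyphenyl)-3-(3-methoxy-4-tosyloxyphenyl)prop-2-enoic acid | OC(=O)/C(=C/c1ccc(OS(=O)(=O)c2ccc(C)cc2)c(OC)c1)c1cccc(OC)c1Br
F6 | step 3 | (E)-2-(2-bromo-3-methoxyphenyl)-3-(3-methoxy-4-tosyloxyphenyl)prop-2-en-1-ol | OC/C(=C/c1ccc(OS(=O)(=O)c2ccc(C)cc2)c(OC)c1)c1cccc(OC)c1Br
F7 | step 3 | triisopropylsilyl ether of F6 | CC(C)[Si](OC/C(=C/c1ccc(OS(=O)(=O)c2ccc(C)cc2)c(OC)c1)c1cccc(OC)c1Br)(C(C)C)C(C)C
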